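The disconnection is the CH2–CH bond that links the exocyclic methylene on the acetoxylated quaternary carbon of the bromodimethylcyclohexane (ring A) to the cyclopentane methine (ring B) of the lactone-bridged hydrindane. The feature exploited is the O–C(ring A)–CH2–CH(ring B) array: the oxygenated carbon and its methylene are an opened spiro-epoxide, and the methine is a former alkenyl carbon. One nickel-catalysed reductive coupling of an enantiopure spiro-epoxide with the enol triflate of the tricyclic bromo-lactone forms this bond, frees the tertiary alcohol and leaves a ring-B alkene whose exo-face hydrogenation sets the methine stereocenter.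

Key step: step 14

Notation: ring A = bromodimethylcyclohexane; ring B = cyclopentane; ring C = bromocyclohexane of the hydrindane; ring D = γ-lactone. Hydrindane locants: C-1 (ring-B methine), C-2, C-3, C-3a (quaternary), C-4 (CHBr), C-5, C-6, C-7 (methyl, lactone oxygen), C-7a.

Assumption: the (2R)-2-(methoxymethyl)pyrrolidine amide is taken to steer the alkylation of step 6 to the face that gives the S quaternary carbon; if the sense were opposite, the (2S)-auxiliary would be used.

Step 1
Reactants: 1 5-methylhex-4-enoic acid
Product: 2 (5R)-5-bromo-6,6-dimethyloxan-2-one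
Conditions: NBS (1.2 equiv), quinidine-derived amino-thiocarbamate organocatalyst (10 mol%), CHCl3/toluene, –78 °C
Reagents that add atoms: N-bromosuccinimide, O=C1CCC(=O)N1Br
Why: Catalytic enantioselective bromolactonization, in which the carboxylate opens the catalyst-bound bromonium ion at the dimethyl-substituted carbon (6-endo, Markovnikov) and the chiral bifunctional catalyst selects the alkene face, so the C–Br stereocenter should form as R (the quinine-derived pseudoenantiomer is used if the sense is opposite).

Step 2
Reactants: 2 (5R)-5-bromo-6,6-dimethyloxan-2-one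
Product: 3 (3R)-3-bromo-2,2-dimethyl-6-methylideneoxane
Conditions: Cp2TiMe2 (2.5 equiv), toluene, 65 °C, dark
Reagents that add atoms: dimethyltitanocene, C[Ti+2]C.c1cc[cH-]c1.c1cc[cH-]c1
Why: Petasis methylenation of the lactone carbonyl through Cp2Ti=CH2 under neutral conditions, which should leave the secondary bromide and its stereocenter untouched.

Step 3
Reactants: 3 (3R)-3-bromo-2,2-dimethyl-6-methylideneoxane
Product: 4 (4R)-4-bromo-3,3-dimethylcyclohexan-1-one
Conditions: Me2AlCl (1.5 equiv), CH2Cl2, –78 to –20 °C; 1 M HCl work-up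
Reagents that add atoms: none
Why: Ferrier-type [1,3] O-to-C rearrangement (carbocyclic Petasis–Ferrier manifold), in which the Lewis acid ionises the tertiary C–O bond with assistance from the neighbouring bromine and the aluminium enolate recombines at that tertiary carbon to close the cyclohexanone, so the bromine-bearing stereocenter is carried over unchanged.

Step 4
Reactants: 4 (4R)-4-bromo-3,3-dimethylcyclohexan-1-one
Product: 5 (3S,6R)-6-bromo-5,5-dimethyl-1-oxaspiro[2.5]octane
Conditions: Me3S+ I– (1.3 equiv), n-BuLi, THF, 0 °C; then 4, –10 °C to rt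
Reagents that add atoms: trimethylsulfonium iodide, C[S+](C)C.[I-]
Why: Corey–Chaykovsky epoxidation, where the ylide should add from the equatorial direction because the axial methyl of the gem-dimethyl group blocks axial attack in the bromine-equatorial chair, placing the new CH2 equatorial and the oxygen axial, cis to bromine (substrate control).

Step 5
Reactants: 6 2-methoxy-5-methylbenzoic acid; 7 (2R)-2-(methoxymethyl)pyrrolidine
Product: 9 (2-methoxy-5-methylphenyl)[(2R)-2-(methoxymethyl)pyrrolidin-1-yl]methanone, via acyl chloride 8 (not isolated)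
Conditions: (COCl)2, DMF (cat.), CH2Cl2, 0 °C to rt; then 7, Et3N, CH2Cl2, 0 °C
Reagents that add atoms: none
Why: Standard acid chloride formation and amidation, which installs the chiral auxiliary without touching its stereocenter.

Step 6
Reactants: 9 (2-methoxy-5-methylphenyl)[(2R)-2-(methoxymethyl)pyrrolidin-1-yl]methanone; 10 2-(2-bromoethyl)-1,3-dioxolane
Product: 12 {(1S)-1-[2-(1,3-dioxolan-2-yl)ethyl]-2-methoxy-5-methylcyclohexa-2,5-dien-1-yl}[(2R)-2-(methoxymethyl)pyrrolidin-1-yl]methanone, via potassium dienolate 11 (not isolated)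
Conditions: K (2.2 equiv), NH3(l)/THF, t-BuOH (1 equiv), –78 °C; then 10, –78 °C to rt
Reagents that add atoms: none
Why: Birch reduction–alkylation, in which reduction with protonation para to the carboxamide (methyl- and methoxy-bearing carbons stay sp2) gives dienolate 11, alkylated at the ipso carbon on the face left open by the potassium-chelated chiral pyrrolidine, setting the quaternary stereocenter as S (auxiliary control).

Step 7
Reactants: 12 Birch-alkylated diene amide
Product: 13 3-[(1S)-1-{[(2R)-2-(methoxymethyl)pyrrolidin-1-yl]carbonyl}-3-methyl-6-oxocyclohex-2-en-1-yl]propanal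
Conditions: 1 M HCl, THF, rt
Reagents that add atoms: water, O
Why: Acid hydrolysis of the enol ether and the dioxolane, where the remaining alkene cannot move into conjugation through the quaternary carbon and the quaternary stereocenter is untouched.

Step 8
Reactants: 13 keto aldehyde amide
Product: 15 (3aS,7S,7aR)-1-hydroxy-7-methyl-4-oxooctahydro-1H-indene-3a,7-carbolactone (C-1 epimer mixture), via cyclic iminium ether 14 (not isolated)
Conditions: Me2AlCl (3 equiv), CH2Cl2, –78 to 0 °C; then 1 M HCl, THF, rt
Reagents that add atoms: water, O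
Why: Intramolecular Prins (cationic carbonyl-ene) cyclization terminated by lactonization, in which the alkene carbon next to the quaternary centre attacks the activated aldehyde (5-exo) on the only face the three-carbon tether can reach, closing ring B cis-fused (C-7a), while the tertiary cation at C-7 is captured on the opposite face by the amide oxygen held on C-3a to give iminium ether 14, whose hydrolysis closes ring D and releases the auxiliary; olefinic ene-type by-products re-enter the same cation in the acidic work-up, and the C-1 epimers converge later at the ketone.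

Step 9
Reactants: 15 hydroxy keto lactone
Product: 16 C-4 oxime of 15
Conditions: NH2OH·HCl, NaOAc, EtOH, 50 °C
Reagents that add atoms: hydroxylamine hydrochloride, [NH3+]O.[Cl-]
Why: Oxime formation at the only ketone, which should be faster than attack on the hindered bridged lactone.

Step 10
Reactants: 16 C-4 oxime
Product: 17 (3aS,7S,7aR)-4-amino-1-hydroxy-7-methyloctahydro-1H-indene-3a,7-carbolactone (C-1 and C-4 epimer mixtures)
Conditions: Zn dust, AcOH, 50 °C
Reagents that add atoms: none
Why: Dissolving-metal reduction of the oxime to the primary amine, whose configuration at C-4 is irrelevant because the next step passes through a planar radical.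

Step 11
Reactants: 17 amino lactone
Product: 19 (3aR,4R,7S,7aR)-4-bromo-1-hydroxy-7-methyloctahydro-1H-indene-3a,7-carbolactone (C-1 epimer mixture), via monoalkyl diazene 18 (not isolated)
Conditions: N-(benzyloxy)-N-(pivaloyloxy)-4-(trifluoromethyl)benzamide (1.3 equiv), BrCCl3/MeCN, 45 °C
Reagents that add atoms: bromotrichloromethane, BrC(Cl)(Cl)Cl
Why: Deaminative bromination of a primary amine, in which N-amination by the anomeric amide gives diazene 18 that loses N2 in a radical chain, and the secondary C-4 radical should take bromine from BrCCl3 on its equatorial face, away from the syn-axial C-1 carbon of ring B, giving the equatorial bromide cis to the lactone carbonyl (substrate control, also the more stable epimer).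

Step 12
Reactants: 19 bromo hydroxy lactone
Product: 20 (3aR,4R,7S,7aS)-4-bromo-7-methyl-1-oxooctahydro-1H-indene-3a,7-carbolactone
Conditions: Dess–Martin periodinane, CH2Cl2, 0 °C to rt
Reagents that add atoms: none
Why: Dess–Martin oxidation of the secondary alcohol under neutral conditions, which converges both C-1 epimers and avoids base-induced loss of the β-acyloxy lactone oxygen.

Step 13
Reactants: 20 bromo keto lactone
Product: 22 C-1 enol triflate of 20 (C-1=C-2 double bond; 3aR,4R,7S,7aS), via potassium enolate 21 (not isolated)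
Conditions: KN(SiMe3)2 (1.05 equiv), THF, –78 °C; then PhNTf2, –78 to –20 °C
Reagents that add atoms: N-phenylbis(trifluoromethanesulfonimide), O=S(=O)(N(c1ccccc1)S(=O)(=O)C(F)(F)F)C(F)(F)F
Why: Kinetic deprotonation at the unhindered C-2 methylene rather than the ring-fusion methine (whose enolate would expel the lactone oxygen), followed by O-triflation, which fixes the alkene regiochemistry and leaves C-7a untouched.

Step 14
Reactants: 22 enol triflate of the tricyclic bromo lactone; 5 (3S,6R)-6-bromo-5,5-dimethyl-1-oxaspiro[2.5]octane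
Product: 24 (1R,4R)-4-bromo-1-{[(3aR,4R,7S,7aS)-4-bromo-7-methyl-3a,7-carbolactone-3,3a,4,5,6,7-hexahydro-7aH-inden-1-yl]methyl}-3,3-dimethylcyclohexan-1-ol, via iodohydrin 23 (not isolated)
Conditions: NiCl2(dme) (10 mol%), 2,2'-bipyridine (10 mol%), NaI (25 mol%), Et3N·HCl (2 equiv), Mn powder (2 equiv), DMPU, rt
Reagents that add atoms: none
Why: Iodide and the ammonium salt open epoxide 5 at its unhindered CH2 to give iodohydrin 23, while zerovalent nickel adds oxidatively to the alkenyl triflate; manganese-reduced nickel then abstracts iodine from 23, the primary β-hydroxyalkyl radical is captured at nickel, and reductive elimination forms the C(sp2)–C(sp3) bond. The closest known reaction type is the nickel-catalysed reductive cross-electrophile coupling of epoxides with aryl and alkenyl halides or triflates under iodide co-catalysis. No ring is closed in this step. No stereocenter is created: the carbinol configuration comes unchanged from 5 because its C–O bond is never broken, and C-1 of ring B is set in step 15. The step needs regioselective opening at CH2, secured by the fully substituted spiro carbon, and chemoselectivity for the primary iodide and the alkenyl triflate over the two secondary bromides, which are shielded by adjacent quaternary carbons. β-Hydride elimination is excluded because the carbon β to nickel bears no hydrogen.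

Step 15
Reactants: 24 coupled homoallylic alcohol
Product: 25 (1R,4R)-4-bromo-1-{[(1R,3aR,4R,7S,7aS)-4-bromo-7-methyl-3a,7-carbolactone-octahydro-1H-inden-1-yl]methyl}-3,3-dimethylcyclohexan-1-ol
Conditions: H2 (1 atm), [Ir(cod)(PCy3)(py)]PF6 (5 mol%), CH2Cl2, rt
Reagents that add atoms: none
Why: Homogeneous hydrogenation of the trisubstituted ring-B alkene, in which hydrogen should arrive on the exo face (the face of the 7a-hydrogen, away from the fully substituted C-7), setting C-1 as R with the side chain on the concave face (substrate control) and sparing both alkyl bromides.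

Step 16
Reactants: 25 tertiary alcohol
Product: 26 (1R,4R)-4-bromo-1-{[(1R,3aR,4R,7S,7aS)-4-bromo-7-methyl-3a,7-carbolactone-octahydro-1H-inden-1-yl]methyl}-3,3-dimethylcyclohexyl acetate (CNP0133010.1)
Conditions: Ac2O (5 equiv), DMAP (1 equiv), Et3N, CH2Cl2, 40 °C
Reagents that add atoms: acetic anhydride, CC(=O)OC(C)=O
Why: DMAP-catalysed acylation of the tertiary alcohol, which touches no stereocenter and should leave the lactone and both bromides intact.

Compound list
1 | 5-methylhex-4-enoic acid | CC(C)=CCCC(=O)O | starting material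
2 | (5R)-5-bromo-6,6-dimethyloxan-2-one | O=C1CC[C@@H](Br)C(C)(C)O1 | intermediate
3 | (3R)-3-bromo-2,2-dimethyl-6-methylideneoxane | C=C1CC[C@@H](Br)C(C)(C)O1 | intermediate
4 | (4R)-4-bromo-3,3-dimethylcyclohexan-1-one | O=C1CC[C@@H](Br)C(C)(C)C1 | intermediate
5 | (3S,6R)-6-bromo-5,5-dimethyl-1-oxaspiro[2.5]octane (epoxide oxygen axial, cis to bromine) | C1O[C@]12CC[C@@H](Br)C(C)(C)C2 | intermediate
6 | 2-methoxy-5-methylbenzoic acid | COc1ccc(C)cc1C(=O)O | starting material
7 | (2R)-2-(methoxymethyl)pyrrolidine | COC[C@H]1CCCN1 | starting material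
8 | 2-methoxy-5-methylbenzoyl chloride | COc1ccc(C)cc1C(=O)Cl | intermediate
9 | (2-methoxy-5-methylphenyl)[(2R)-2-(methoxymethyl)pyrrolidin-1-yl]methanone | COc1ccc(C)cc1C(=O)N1CCC[C@@H]1COC | intermediate
10 | 2-(2-bromoethyl)-1,3-dioxolane | BrCCC1OCCO1 | starting material
11 | potassium amide dienolate of 1,4-dihydro-9 (exocyclic enolate on the 2-methoxy-5-methylcyclohexa-2,5-dienylidene ring) | [K+].[O-]C(N1CCC[C@@H]1COC)=C1C=C(C)CC=C1OC | intermediate
12 | {(1S)-1-[2-(1,3-dioxolan-2-yl)ethyl]-2-methoxy-5-methylcyclohexa-2,5-dien-1-yl}[(2R)-2-(methoxymethyl)pyrrolidin-1-yl]methanone | O1CCOC1CC[C@]2(C(=O)N3CCC[C@@H]3COC)C=C(C)CC=C2OC | intermediate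
13 | 3-[(1S)-1-{[(2R)-2-(methoxymethyl)pyrrolidin-1-yl]carbonyl}-3-methyl-6-oxocyclohex-2-en-1-yl]propanal | O=CCC[C@]1(C(=O)N2CCC[C@@H]2COC)C=C(C)CCC1=O | intermediate
14 | cyclic iminium ether chloride: C-3a carboximidate of the 1-hydroxy-7-methyl-4-oxooctahydroindene core, imidate oxygen on C-7, nitrogen in the (2R)-2-(methoxymethyl)pyrrolidinium ring | OC2CC[C@@]34C(=[N+]5CCC[C@@H]5COC)O[C@@](C)(CCC3=O)[C@@H]24.[Cl-] | intermediate
15 | (3aS,7S,7aR)-1-hydroxy-7-methyl-4-oxooctahydro-1H-indene-3a,7-carbolactone (rings B/C cis-fused, lactone on the 7a-H face, C-1 epimers) | OC2CC[C@@]34C(=O)O[C@@](C)(CCC3=O)[C@@H]24 | intermediate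
16 | C-4 oxime of 15 (oxime geometry unspecified) | OC2CC[C@@]34C(=O)O[C@@](C)(CCC3=NO)[C@@H]24 | intermediate
17 | (3aS,7S,7aR)-4-amino-1-hydroxy-7-methyloctahydro-1H-indene-3a,7-carbolactone (C-1 and C-4 epimers) | OC2CC[C@@]34C(=O)O[C@@](C)(CCC3N)[C@@H]24 | intermediate
18 | C-4 diazene (C–N=NH) derived from 17 | OC2CC[C@@]34C(=O)O[C@@](C)(CCC3N=N)[C@@H]24 | intermediate
19 | (3aR,4R,7S,7aR)-4-bromo-1-hydroxy-7-methyloctahydro-1H-indene-3a,7-carbolactone (bromine equatorial, cis to the lactone carbonyl; C-1 epimers) | OC2CC[C@@]34C(=O)O[C@@](C)(CC[C@H]3Br)[C@@H]24 | intermediate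
20 | (3aR,4R,7S,7aS)-4-bromo-7-methyl-1-oxooctahydro-1H-indene-3a,7-carbolactone | O=C2CC[C@@]34C(=O)O[C@@](C)(CC[C@H]3Br)[C@@H]24 | intermediate
21 | potassium C-1 enolate of 20 (C-1=C-2) | [K+].[O-]C2=CC[C@@]34C(=O)O[C@@](C)(CC[C@H]3Br)[C@@H]24 | intermediate
22 | (3aR,4R,7S,7aS)-4-bromo-7-methyl-3a,7-carbolactone-3,3a,4,5,6,7-hexahydro-7aH-inden-1-yl trifluoromethanesulfonate | O=S(=O)(OC2=CC[C@@]34C(=O)O[C@@](C)(CC[C@H]3Br)[C@@H]24)C(F)(F)F | intermediate
23 | (1S,4R)-4-bromo-1-(iodomethyl)-3,3-dimethylcyclohexan-1-ol | O[C@@]1(CI)CC[C@@H](Br)C(C)(C)C1 | intermediate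
24 | (1R,4R)-4-bromo-1-{[(3aR,4R,7S,7aS)-4-bromo-7-methyl-3a,7-carbolactone-3,3a,4,5,6,7-hexahydro-7aH-inden-1-yl]methyl}-3,3-dimethylcyclohexan-1-ol | O[C@@]1(CC2=CC[C@@]34C(=O)O[C@@](C)(CC[C@H]3Br)[C@@H]24)CC[C@@H](Br)C(C)(C)C1 | intermediate
25 | (1R,4R)-4-bromo-1-{[(1R,3aR,4R,7S,7aS)-4-bromo-7-methyl-3a,7-carbolactone-octahydro-1H-inden-1-yl]methyl}-3,3-dimethylcyclohexan-1-ol | O[C@@]1(C[C@H]2CC[C@@]34C(=O)O[C@@](C)(CC[C@H]3Br)[C@@H]24)CC[C@@H](Br)C(C)(C)C1 | intermediate
26 | (1R,4R)-4-bromo-1-{[(1R,3aR,4R,7S,7aS)-4-bromo-7-methyl-3a,7-carbolactone-octahydro-1H-inden-1-yl]methyl}-3,3-dimethylcyclohexyl acetate | CC(=O)O[C@@]1(C[C@H]2CC[C@@]34C(=O)O[C@@](C)(CC[C@H]3Br)[C@@H]24)CC[C@@H](Br)C(C)(C)C1 | target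

Total step count: 16. Longest linear sequence: 12 steps (steps 5 to 16); the epoxide branch takes 4 steps (steps 1 to 4).

Steps most likely to fail

Step 14. The low-valent nickel and manganese may also activate the two secondary alkyl bromides, or reduce or dimerise the alkenyl triflate faster than the β-hydroxyalkyl radical is captured. The fallback replaces the radical manifold by a two-electron coupling and sets out from epoxide 5. Borylative ring opening with B2pin2 (CuCl, Xantphos, KOtBu, MeOH, THF, rt) should give (1S,4R)-4-bromo-3,3-dimethyl-1-[(4,4,5,5-tetramethyl-1,3,2-dioxaborolan-2-yl)methyl]cyclohexan-1-ol F1. Suzuki–Miyaura coupling of F1 with enol triflate 22 (Pd(OAc)2, RuPhos, K3PO4, toluene/H2O, 80 °C) returns to the route at 24.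

Step 3. The bromine-bridged tertiary cation may lose a proton or hand its bromine to the aluminium enolate instead of recombining at carbon. The fallback sets out from lactone 2. Addition of MeLi (1.05 equiv, THF, –78 °C) should give the lactol (5R)-5-bromo-2,6,6-trimethyloxan-2-ol F2, the ring tautomer of the bromohydrin methyl ketone. Catalytic TfOH in (CF3)2CHOH at 0 °C then ionises the tertiary C–O bond with bromine participation, and the ketone enol closes the ring, returning at 4.

Step 8. Proton loss from the tertiary cation or aldol-type reactions of the keto aldehyde may outrun closure of the strained lactone.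

Further compounds
F1 | step 14 | (1S,4R)-4-bromo-3,3-dimethyl-1-[(4,4,5,5-tetramethyl-1,3,2-dioxaborolan-2-yl)methyl]cyclohexan-1-ol | O[C@@]1(CB2OC(C)(C)C(C)(C)O2)CC[C@@H](Br)C(C)(C)C1
F2 | step 3 | (5R)-5-bromo-2,6,6-trimethyloxan-2-ol | CC1(O)CC[C@@H](Br)C(C)(C)O1
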